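**Retrosynthetic overview**
1. Target 8 ⇒ methyl isocupressate 6. The C14–O bond and the C13=C16 alkene come from one enantioselective oxidative allylic transposition: Ti/D-tartrate oxygen transfer to C13=C14, then directed opening of C13–O with loss of a C16 proton.
2. 6 ⇒ dimethyl agathate 4 by chemoselective 1,2-reduction of the conjugated C15 ester; the hindered axial C19 ester stays.
3. 4 ⇒ agathic acid 1 by double O-methylation.
4. Rings: none is formed. The trans-decalin (rings A and B, with C4, C5, C9, C10) is bought intact with 1 and never touched; C14 is the only stereocentre made.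

Assumption: natural agathic acid, a catalogue labdane diacid and the main acid of Manila copal resin, is taken as the commercial starting material; labdane numbering is used throughout.

**Step 1**
Reactants: 1 agathic acid
Product: 4 dimethyl agathate, via C15 monomethyl ester 2 (not isolated), via C19 monomethyl ester 3 (not isolated)
Conditions: MeI (3 equiv), K2CO3 (3 equiv), DMF, 25 °C, 14 h
Reagents that add atoms: iodomethane, CI
Why: Carboxylate SN2 O-alkylation forms the bond at oxygen, two atoms away from the quaternary C4, so even the axial C19 acid is esterified; K2CO3 is too weak to isomerise the enoate and no stereocentre is touched.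

**Step 2**
Reactants: 4 dimethyl agathate
Product: 6 methyl isocupressate, via enal 5 (not isolated)
Conditions: DIBAL-H (2.3 equiv), CH2Cl2, −78 °C, 1.5 h; MeOH, then aq. Rochelle salt
Reagents that add atoms: none
Why: Chemoselective DIBAL-H 1,2-reduction of an α,β-unsaturated ester (through the enal) gives the (E)-allylic alcohol, while the axial neopentyl C19 ester, shielded by the 1,3-diaxial C20 methyl, is not attacked at −78 °C; no stereocentre is formed and the E geometry is kept.

**Step 3**
Reactants: 6 methyl isocupressate
Product: 8 methyl (14S)-14,15-dihydroxylabda-8(17),13(16)-dien-19-oate (target), via epoxy alcohol 7 (not isolated)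
Conditions: Ti(OiPr)4 (10 mol %), D-(−)-DET (12 mol %), TBHP (1.3 equiv, decane), 4 Å MS, CH2Cl2, −20 °C; P(OMe)3 (0.4 equiv), −20 °C; then Ti(OiPr)4 (2.0 equiv), −20 → 25 °C; aq. tartaric acid
Reagents that add atoms: tert-butyl hydroperoxide, CC(C)(C)OO
Why: Proposed new method: a one-flask enantioselective oxidative allylic transposition (formal asymmetric oxygen-ene reaction). Stage 1 is a Katsuki–Sharpless asymmetric epoxidation in which the Ti/D-(−)-tartrate template delivers oxygen to the face of the geraniol-type (E)-alkene that gives the (13R,14R)-epoxy alkoxide (catalyst control, about 95:5 expected; the isolated C8(17) alkene and the ester are inert), which makes the C14–O bond and fixes C14. After the excess peroxide is destroyed, tartrate-free Ti(OiPr)4 binds the C15 alkoxide and the epoxide oxygen in a five-membered chelate, the tertiary C13–O bond is loosened, and a titanium-bound isopropoxide removes a proton from the C16 methyl (cis to the CH2O–Ti arm) through a six-membered syn-elimination, so C13=C16 forms and the untouched C14–O becomes the (14S)-carbinol (the R to S change is only a change of CIP priorities). The closest known reactions are Sharpless asymmetric epoxidation with in-situ derivatisation and the separate stoichiometric Ti(OiPr)4 rearrangement of 2,3-epoxy alcohols to allylic 1,2-diols; to my knowledge their merger into a single enantioselective operation has not been described.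

**Compound list**
1 | agathic acid, (13E)-labda-8(17),13-diene-15,19-dioic acid, (4S,5R,9S,10R) | C/C(=C\C(=O)O)CC[C@H]1C(=C)CC[C@@H]2[C@]1(C)CCC[C@]2(C)C(=O)O | starting material
2 | 15-methyl hydrogen agathate (C15 methyl ester, C19 acid; present as its potassium salt) | C/C(=C\C(=O)OC)CC[C@H]1C(=C)CC[C@@H]2[C@]1(C)CCC[C@]2(C)C(=O)O | intermediate
3 | 19-methyl hydrogen agathate (C19 methyl ester, C15 acid; present as its potassium salt) | C/C(=C\C(=O)O)CC[C@H]1C(=C)CC[C@@H]2[C@]1(C)CCC[C@]2(C)C(=O)OC | intermediate
4 | dimethyl agathate, dimethyl (13E)-labda-8(17),13-diene-15,19-dioate | C/C(=C\C(=O)OC)CC[C@H]1C(=C)CC[C@@H]2[C@]1(C)CCC[C@]2(C)C(=O)OC | intermediate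
5 | methyl (13E)-15-oxolabda-8(17),13-dien-19-oate (enal) | C/C(=C\C=O)CC[C@H]1C(=C)CC[C@@H]2[C@]1(C)CCC[C@]2(C)C(=O)OC | intermediate
6 | methyl isocupressate, methyl (13E)-15-hydroxylabda-8(17),13-dien-19-oate | C/C(=C\CO)CC[C@H]1C(=C)CC[C@@H]2[C@]1(C)CCC[C@]2(C)C(=O)OC | intermediate
7 | methyl (13R,14R)-13,14-epoxy-15-hydroxylabd-8(17)-en-19-oate (C16 methyl cis to CH2OH on the oxirane) | C[C@]1(CC[C@H]2C(=C)CC[C@@H]3[C@]2(C)CCC[C@]3(C)C(=O)OC)O[C@@H]1CO | intermediate
8 | methyl (14S)-14,15-dihydroxylabda-8(17),13(16)-dien-19-oate, (4S,5R,9S,10R) core | C=C(CC[C@H]1C(=C)CC[C@@H]2[C@]1(C)CCC[C@]2(C)C(=O)OC)[C@H](O)CO | target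

**Step count and risks**
Total step count: 3. Longest linear sequence: 3 steps (1 → 4 → 6 → 8).

Steps most likely to fail, in order of risk:

Step 3 (the proposed new step). The oxygen transfer is standard; the risk lies in the second stage run in the same flask. Residual tartrate, tert-butanol or isopropoxide may open the epoxide at C13 instead of eliminating, the nucleophilic C8(17) alkene may cyclise onto the titanium-activated C13, and any surviving peroxide would epoxidise the new allylic alcohol of 8. The fallback uses known chemistry, sets out from 6 and comes back at 8. The single-flask transposition is given up for two separate literature reactions. First, the ordinary catalytic Sharpless epoxidation of 6 (Ti(OiPr)4, D-(−)-DET, TBHP, 4 Å MS, −20 °C) with aqueous work-up and chromatographic isolation of epoxy alcohol 7. Second, on pure 7 and free of tartrate, peroxide and tert-butanol, the established hydroxyl-directed Ti(OiPr)4 rearrangement of a 2,3-epoxy alcohol to the allylic 1,2-diol (Ti(OiPr)4 1.5–2 equiv, CH2Cl2, 25 °C), giving 8. No compound outside the list is made (F0).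

Step 2. DIBAL-H may begin to reduce the C19 ester or stop partly at enal 5. The fallback sets out from 4 and comes back at 6, replacing direct hydride chemoselection by hydrolytic differentiation of the two esters. KOH in aqueous MeOH at 60 °C saponifies only the unhindered conjugated C15 ester and gives 19-methyl hydrogen agathate 3, isolated here. Ethyl chloroformate and Et3N (THF, −10 °C) convert 3 into the mixed ethyl carbonic anhydride F1, which NaBH4 (THF/H2O, 0 °C) reduces to allylic alcohol 6.

Step 1. This is the lowest risk; the only concern is incomplete alkylation of the hindered C19 carboxylate, leaving 2. The fallback sets out from 1 and comes back at 4. Anionic carboxylate alkylation is replaced by base-free diazoalkane esterification (TMSCHN2, PhMe/MeOH 4:1, 0 → 25 °C), in which the free acid protonates the reagent and the resulting ion pair collapses to the methyl ester at both carboxyl groups. No compound outside the list is made (F0).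

**Further compounds**
F0 | step 3 | none | none
F1 | step 2 | (13E)-19-methoxy-19-oxolabda-8(17),13-dien-15-oic ethyl carbonic anhydride | C/C(=C\C(=O)OC(=O)OCC)CC[C@H]1C(=C)CC[C@@H]2[C@]1(C)CCC[C@]2(C)C(=O)OC
F0 | step 1 | none | none
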